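A small charge of electrophile stands in 0.0660 M of nucleophile in spring and 0.0330 M in autumn, and we read each flask after 40 h.

| setting | spring | autumn |
|---|---|---|
| electrophile | 0.011 M | 0.011 M |
| nucleophile | 0.0660 M | 0.0330 M |
| time | 40 h | 40 h |

    electrophile + nucleophile → acid set free + target (k1 = 1.5 × 10⁻⁴ M⁻¹ s⁻¹)
    nucleophile + acid set free ⇌ protonated nucleophile, settled at all times (K2 = 13000 M⁻¹)
    target → over-reaction product (k3 = 1.6 × 10⁻⁶ s⁻¹)
    electrophile + target ⇌ idle adduct, settled at all times (K4 = 40 M⁻¹)

- part of the electrophile that has reacted at the end, spring
- part of the electrophile that has reacted at the end, autumn
- what raising the concentration of nucleophile from its lowest to its highest value here does to the part of the electrophile that has reacted (changes below 5 percentage points count as none) (it rises / no change / it falls)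

- percentages count the electrophile that a species holds: one idle adduct counts as two
- target is meant together with its idle adduct
- in an amount of target, one idle adduct counts as one target
- what has gone from electrophile into another species counts as reacted, even if it can come back
- run time (spring): 40 h

The bench habit calls this nucleophile in excess and treats the first step as pseudo-first-order. With [nucleophile] held at its charge, the autumn half-life of electrophile is 39 h, and the part gone by the end is 76.0% in spring and 51.0% in autumn.

The habit ends where the charge stops being large against what the run spends. The second step, kept at balance, has 430 as its constant times autumn's starting [nucleophile], so we take each acid set free as caught at once, and each turnover costs 2 nucleophiles. The nucleophile bill, the share of the nucleophile charge that full turnover of the electrophile spends at that price, is 0.667 in autumn and 0.333 in spring. Neither is small, so [nucleophile] falls during the run.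

Let f be the part turned over. We put [nucleophile] = charge × (one minus bill × f) into the rate law and integrate, which gives f = (G − 1)/(G − bill). Here G is the exponential of the first step's constant, times the time, times the surplus of [nucleophile] charged over 2 [electrophile] charged. G is 2.59 in spring and 1.27 in autumn. We commit to 70.4% in spring and 44.6% in autumn, so the verdict is: it rises. Our reckoning leaves out the idle adduct, whose electrophile also counts as reacted; the fourth step's constant times autumn's starting [electrophile] is 0.44.

The forecast gives 71% and 49% and says it rises, on the ground that “each acid released ties up a second nucleophile”. Its autumn figure is higher than ours.

The simulation gives 72.5% in spring and 49.5% in autumn: it rises, by 23 percentage points. The forecast held. The same bill serves the autumn flask read at 3.0 d: G becomes 1.53, so f is 61.6% and free nucleophile is 58.9% of its charge. That flask shows free nucleophile at 61.1% of its charge, target with its idle adduct and over-reaction product together at 58.4% of the electrophile charged, and 64.8% of the electrophile reacted.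

The rate constants are assumed, and the outcome is calculated.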